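**Strategy.** In ring C of the target, C2 is a CH2 group held only by O1 and the stereogenic C3, so it can be drawn from the methyl carbon of an aryl methyl ether on ring A. The route is built on cutting the C2–C3 bond: a chiral dirhodium carboxylate turns an α-aryl-α-diazo ketone into a carbenoid at C3 that inserts into a C–H bond of one of two equivalent ortho-methoxy groups, which closes ring C and sets (3R) in a single operation. The precursor is a diazo deoxybenzoin with a 2,6-dimethoxy-4-silyloxy ring A and a prenylated ring B whose catechol is tied up as a silylene, so that only silicon groups lie near the carbenoid.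

Key step: step 11

Assumption: the facial sense of Rh2(S-PTTL)4 (dirhodium tetrakis[N-phthaloyl-(S)-tert-leucinate]) on this substrate class cannot be taken from precedent; the route is written for the S ligands, and Rh2(R-PTTL)4 would be used if the carbenoid were attacked from the other face.

Locants follow isoflavanone numbering (O1, C2, C3, C4 in ring C; primed numbers in ring B).

Step 1
Reactants: 1 3,5-dimethoxyphenol
Product: 2 (3,5-dimethoxyphenoxy)triisopropylsilane
Conditions: TIPSCl, imidazole, DMF, rt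
Reagents that add atoms: chlorotriisopropylsilane (TIPSCl), CC(C)[Si](Cl)(C(C)C)C(C)C
Why: Silylation of a phenol to its silyl ether is routine, and the bulky TIPS group later keeps lithiation away from its own ortho positions and offers the carbenoid no reachable C–H bond.

Step 2
Reactants: 3 2,3-dihydroxy-4-methoxybenzaldehyde
Product: 4 5-bromo-2,3-dihydroxy-4-methoxybenzaldehyde
Conditions: Br2 (1 equiv), NaOAc, AcOH, 0 °C → rt
Reagents that add atoms: bromine, BrBr
Why: Electrophilic aromatic bromination should go to C5, which is para to the 2-hydroxyl, ortho to the methoxy group and meta to the formyl group, whereas C6 is ortho to the deactivating aldehyde.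

Step 3
Reactants: 4 5-bromo-2,3-dihydroxy-4-methoxybenzaldehyde
Product: 5 6-bromo-2,2-di-tert-butyl-7-methoxy-1,3,2-benzodioxasilole-4-carbaldehyde
Conditions: t-Bu2Si(OTf)2, 2,6-lutidine, CH2Cl2, 0 °C → rt
Reagents that add atoms: di-tert-butylsilyl bis(trifluoromethanesulfonate), CC(C)(C)[Si](OS(=O)(=O)C(F)(F)F)(OS(=O)(=O)C(F)(F)F)C(C)(C)C
Why: Cyclic silylene formation with the reactive bis(triflate) masks both catechol oxygens in one group that has no C–H bond α to oxygen and is removable by fluoride.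

Step 4
Reactants: 5 6-bromo-2,2-di-tert-butyl-7-methoxy-1,3,2-benzodioxasilole-4-carbaldehyde
Product: 6 6-bromo-2,2-di-tert-butyl-7-methoxy-4-(2-methoxyethenyl)-1,3,2-benzodioxasilole (E/Z mixture)
Conditions: Ph3P(CH2OMe)Cl, NaN(SiMe3)2, THF, −78 → 0 °C
Reagents that add atoms: (methoxymethyl)triphenylphosphonium chloride, COC[P+](c1ccccc1)(c1ccccc1)c1ccccc1.[Cl-]
Why: Wittig olefination with the methoxymethylene ylide gives the enol ether (one-carbon homologation), and a non-nucleophilic amide base at low temperature spares the aryl silyl ether.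

Step 5
Reactants: 6 6-bromo-2,2-di-tert-butyl-7-methoxy-4-(2-methoxyethenyl)-1,3,2-benzodioxasilole
Product: 7 (6-bromo-2,2-di-tert-butyl-7-methoxy-1,3,2-benzodioxasilol-4-yl)acetaldehyde
Conditions: 2 M aq. HCl, THF, rt
Reagents that add atoms: water, O
Why: Acid-catalysed enol ether hydrolysis releases the homologous aldehyde while no acid-sensitive alkene is yet present, and hindered aryl silyl ethers tolerate brief dilute acid.

Step 6
Reactants: 7 (6-bromo-2,2-di-tert-butyl-7-methoxy-1,3,2-benzodioxasilol-4-yl)acetaldehyde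
Product: 8 (6-bromo-2,2-di-tert-butyl-7-methoxy-1,3,2-benzodioxasilol-4-yl)acetic acid
Conditions: NaClO2, NaH2PO4, 2-methyl-2-butene, t-BuOH/H2O, 0 °C → rt
Reagents that add atoms: sodium chlorite, [Na+].[O-]Cl=O
Why: Pinnick oxidation converts the aldehyde to the acid under buffered conditions, with 2-methyl-2-butene trapping hypochlorous acid before it can chlorinate the electron-rich ring.

Step 7
Reactants: 8 (6-bromo-2,2-di-tert-butyl-7-methoxy-1,3,2-benzodioxasilol-4-yl)acetic acid
Product: 9 2-(6-bromo-2,2-di-tert-butyl-7-methoxy-1,3,2-benzodioxasilol-4-yl)-N-methoxy-N-methylacetamide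
Conditions: MeNHOMe·HCl, EDC·HCl, HOBt, i-Pr2NEt, CH2Cl2, 0 °C → rt
Reagents that add atoms: N,O-dimethylhydroxylamine hydrochloride, CNOC.Cl
Why: Carbodiimide-mediated amide coupling gives the Weinreb amide under mild, nearly neutral conditions that leave the silylene and the aryl bromide intact.

Step 8
Reactants: 9 2-(6-bromo-2,2-di-tert-butyl-7-methoxy-1,3,2-benzodioxasilol-4-yl)-N-methoxy-N-methylacetamide; 10 tributyl(3-methylbut-2-en-1-yl)stannane
Product: 11 2-[2,2-di-tert-butyl-7-methoxy-6-(3-methylbut-2-en-1-yl)-1,3,2-benzodioxasilol-4-yl]-N-methoxy-N-methylacetamide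
Conditions: Pd(PPh3)4 (5 mol%), toluene, 100 °C
Reagents that add atoms: none
Why: Stille coupling (oxidative addition of the aryl bromide to zerovalent palladium, allyl transfer from tin, reductive elimination at the less hindered allyl terminus) should give the linear prenyl group under neutral, fluoride-free conditions, and placing it after the acid and oxidant steps protects the alkene.

Step 9
Reactants: 2 (3,5-dimethoxyphenoxy)triisopropylsilane; 11 2-[2,2-di-tert-butyl-7-methoxy-6-(3-methylbut-2-en-1-yl)-1,3,2-benzodioxasilol-4-yl]-N-methoxy-N-methylacetamide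
Product: 13 1-[2,6-dimethoxy-4-(triisopropylsilyloxy)phenyl]-2-[2,2-di-tert-butyl-7-methoxy-6-(3-methylbut-2-en-1-yl)-1,3,2-benzodioxasilol-4-yl]ethan-1-one (deoxybenzoin), via aryllithium 12 (not isolated)
Conditions: n-BuLi, THF, 0 °C → rt; then 11, −78 → −20 °C; aq. NH4Cl
Reagents that add atoms: none
Why: Directed ortho-lithiation takes place at the carbon flanked by both methoxy groups (the bulky silyl ether is a poor director), and Weinreb ketone synthesis stops at the ketone because the metal-chelated adduct collapses only on work-up, low temperature favouring addition over α-deprotonation of the amide.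

Step 10
Reactants: 13 1-[2,6-dimethoxy-4-(triisopropylsilyloxy)phenyl]-2-[2,2-di-tert-butyl-7-methoxy-6-(3-methylbut-2-en-1-yl)-1,3,2-benzodioxasilol-4-yl]ethan-1-one
Product: 14 2-diazo-1-[2,6-dimethoxy-4-(triisopropylsilyloxy)phenyl]-2-[2,2-di-tert-butyl-7-methoxy-6-(3-methylbut-2-en-1-yl)-1,3,2-benzodioxasilol-4-yl]ethan-1-one
Conditions: p-ABSA, DBU, MeCN, 0 °C → rt
Reagents that add atoms: 4-acetamidobenzenesulfonyl azide (p-ABSA), CC(=O)Nc1ccc(cc1)S(=O)(=O)N=[N+]=[N-]
Why: Regitz diazo transfer is standard for benzylic ketones: DBU forms the enolate, which attacks the sulfonyl azide and expels the sulfonamide, and anhydrous amidine base leaves both silicon groups in place.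

Step 11
Reactants: 14 2-diazo-1-[2,6-dimethoxy-4-(triisopropylsilyloxy)phenyl]-2-[2,2-di-tert-butyl-7-methoxy-6-(3-methylbut-2-en-1-yl)-1,3,2-benzodioxasilol-4-yl]ethan-1-one
Product: 15 (3R)-3-[2,2-di-tert-butyl-7-methoxy-6-(3-methylbut-2-en-1-yl)-1,3,2-benzodioxasilol-4-yl]-5-methoxy-7-(triisopropylsilyloxy)-2,3-dihydro-4H-chromen-4-one
Conditions: Rh2(S-PTTL)4 (1 mol%), 4 Å MS, PhCF3, 0 °C → rt, slow addition of 14 at high dilution
Reagents that add atoms: none
Why: Proposed new method: Rh2(S-PTTL)4 should expel N2 from 14 to give a donor/acceptor rhodium carbenoid at C3, which inserts in a concerted but asynchronous, hydride-transfer-like three-centre step into a C–H bond of an ortho-methoxy group (activated by the adjacent oxygen) and so forms the C2–C3 bond. The closest known reaction types are enantioselective dirhodium-carbenoid 1,5-insertions into C–H bonds α to an ether oxygen that give 2,3-dihydrobenzofurans, six-membered closures of ortho-alkoxyaryl diazo ketones onto O–CH2R groups that give chroman-4-ones, and intermolecular C–H functionalisation of methyl ethers by donor/acceptor carbenoids; closure onto an aryl O–CH3 group has not been shown. Ring C is closed as a six-membered ring by 1,6-C–H insertion, the methoxy carbon becoming C2. The only new stereocentre, C3, is the former carbenoid carbon, so its configuration is set under catalyst control by the face that the N-phthaloyl-tert-leucinate ligand wall leaves open to the approaching C–H bond. The step needs chemoselectivity for C–H insertion over oxonium-ylide formation with [1,2]-methyl shift, Wolff rearrangement and bimolecular attack on the prenyl alkene; the substrate answers with two equivalent methoxy groups (either gives 15), a 2,6-disubstituted aroyl group twisted out of the arene plane so that the carbenoid lies over a methyl group and away from the in-plane ether lone pair, and silicon-only substituents on every other nearby oxygen, which removes any five-membered insertion, while slow addition at high dilution suppresses bimolecular paths. The neutral conditions leave the enolisable C3–H untouched.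

Step 12
Reactants: 15 (3R)-3-[2,2-di-tert-butyl-7-methoxy-6-(3-methylbut-2-en-1-yl)-1,3,2-benzodioxasilol-4-yl]-5-methoxy-7-(triisopropylsilyloxy)-2,3-dihydro-4H-chromen-4-one
Product: 16 (3R)-3-[2,2-di-tert-butyl-7-methoxy-6-(3-methylbut-2-en-1-yl)-1,3,2-benzodioxasilol-4-yl]-5-hydroxy-7-(triisopropylsilyloxy)-2,3-dihydro-4H-chromen-4-one
Conditions: MgI2·OEt2 (3 equiv), toluene/Et2O, 50 °C; then 1 M aq. HCl, 0 °C
Reagents that add atoms: none
Why: Chelation-controlled O-demethylation: magnesium bridges the C4 carbonyl and the 5-methoxy oxygen so that iodide removes only that methyl group by SN2 attack while the 4'-methoxy group, which has no carbonyl partner, stays, and in the absence of a Brønsted base the C3 stereocentre should be kept.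

Step 13
Reactants: 16 (3R)-3-[2,2-di-tert-butyl-7-methoxy-6-(3-methylbut-2-en-1-yl)-1,3,2-benzodioxasilol-4-yl]-5-hydroxy-7-(triisopropylsilyloxy)-2,3-dihydro-4H-chromen-4-one
Product: 17 (3R)-3-[2,3-dihydroxy-4-methoxy-5-(3-methylbut-2-en-1-yl)phenyl]-5,7-dihydroxy-2,3-dihydro-4H-chromen-4-one (target)
Conditions: HF·pyridine, pyridine, THF, 0 °C → rt, under argon
Reagents that add atoms: none
Why: Fluoride-driven desilylation cleaves the aryl silyl ether and the catechol silylene in a pyridine-buffered, weakly acidic medium, which avoids base-mediated enolisation at C3 and leaves the prenyl alkene and the 4'-methyl ether untouched.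

**Compound list**

1 | 3,5-dimethoxyphenol | COc1cc(O)cc(OC)c1 | starting material
2 | (3,5-dimethoxyphenoxy)triisopropylsilane | COc1cc(OC)cc(O[Si](C(C)C)(C(C)C)C(C)C)c1 | intermediate
3 | 2,3-dihydroxy-4-methoxybenzaldehyde | COc1ccc(C=O)c(O)c1O | starting material
4 | 5-bromo-2,3-dihydroxy-4-methoxybenzaldehyde | COc1c(Br)cc(C=O)c(O)c1O | intermediate
5 | 6-bromo-2,2-di-tert-butyl-7-methoxy-1,3,2-benzodioxasilole-4-carbaldehyde | COc1c(Br)cc(C=O)c2O[Si](C(C)(C)C)(C(C)(C)C)Oc12 | intermediate
6 | 6-bromo-2,2-di-tert-butyl-7-methoxy-4-(2-methoxyethenyl)-1,3,2-benzodioxasilole (E/Z mixture) | COC=Cc1cc(Br)c(OC)c2O[Si](C(C)(C)C)(C(C)(C)C)Oc12 | intermediate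
7 | (6-bromo-2,2-di-tert-butyl-7-methoxy-1,3,2-benzodioxasilol-4-yl)acetaldehyde | O=CCc1cc(Br)c(OC)c2O[Si](C(C)(C)C)(C(C)(C)C)Oc12 | intermediate
8 | (6-bromo-2,2-di-tert-butyl-7-methoxy-1,3,2-benzodioxasilol-4-yl)acetic acid | OC(=O)Cc1cc(Br)c(OC)c2O[Si](C(C)(C)C)(C(C)(C)C)Oc12 | intermediate
9 | 2-(6-bromo-2,2-di-tert-butyl-7-methoxy-1,3,2-benzodioxasilol-4-yl)-N-methoxy-N-methylacetamide | CON(C)C(=O)Cc1cc(Br)c(OC)c2O[Si](C(C)(C)C)(C(C)(C)C)Oc12 | intermediate
10 | tributyl(3-methylbut-2-en-1-yl)stannane | CCCC[Sn](CCCC)(CCCC)CC=C(C)C | starting material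
11 | 2-[2,2-di-tert-butyl-7-methoxy-6-(3-methylbut-2-en-1-yl)-1,3,2-benzodioxasilol-4-yl]-N-methoxy-N-methylacetamide | CON(C)C(=O)Cc1cc(CC=C(C)C)c(OC)c2O[Si](C(C)(C)C)(C(C)(C)C)Oc12 | intermediate
12 | [2,6-dimethoxy-4-(triisopropylsilyloxy)phenyl]lithium (formed in the flask) | [Li]c1c(OC)cc(O[Si](C(C)C)(C(C)C)C(C)C)cc1OC | intermediate
13 | 1-[2,6-dimethoxy-4-(triisopropylsilyloxy)phenyl]-2-[2,2-di-tert-butyl-7-methoxy-6-(3-methylbut-2-en-1-yl)-1,3,2-benzodioxasilol-4-yl]ethan-1-one | COc1cc(O[Si](C(C)C)(C(C)C)C(C)C)cc(OC)c1C(=O)Cc1cc(CC=C(C)C)c(OC)c2O[Si](C(C)(C)C)(C(C)(C)C)Oc12 | intermediate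
14 | 2-diazo-1-[2,6-dimethoxy-4-(triisopropylsilyloxy)phenyl]-2-[2,2-di-tert-butyl-7-methoxy-6-(3-methylbut-2-en-1-yl)-1,3,2-benzodioxasilol-4-yl]ethan-1-one | COc1cc(O[Si](C(C)C)(C(C)C)C(C)C)cc(OC)c1C(=O)C(=[N+]=[N-])c1cc(CC=C(C)C)c(OC)c2O[Si](C(C)(C)C)(C(C)(C)C)Oc12 | intermediate
15 | (3R)-3-[2,2-di-tert-butyl-7-methoxy-6-(3-methylbut-2-en-1-yl)-1,3,2-benzodioxasilol-4-yl]-5-methoxy-7-(triisopropylsilyloxy)-2,3-dihydro-4H-chromen-4-one | COc1c(CC=C(C)C)cc([C@@H]2COc3cc(O[Si](C(C)C)(C(C)C)C(C)C)cc(OC)c3C2=O)c2O[Si](C(C)(C)C)(C(C)(C)C)Oc12 | intermediate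
16 | (3R)-3-[2,2-di-tert-butyl-7-methoxy-6-(3-methylbut-2-en-1-yl)-1,3,2-benzodioxasilol-4-yl]-5-hydroxy-7-(triisopropylsilyloxy)-2,3-dihydro-4H-chromen-4-one | COc1c(CC=C(C)C)cc([C@@H]2COc3cc(O[Si](C(C)C)(C(C)C)C(C)C)cc(O)c3C2=O)c2O[Si](C(C)(C)C)(C(C)(C)C)Oc12 | intermediate
17 | (3R)-3-[2,3-dihydroxy-4-methoxy-5-(3-methylbut-2-en-1-yl)phenyl]-5,7-dihydroxy-2,3-dihydro-4H-chromen-4-one | COc1c(CC=C(C)C)cc([C@@H]2COc3cc(O)cc(O)c3C2=O)c(O)c1O | target

**Step count.** Total: 13 steps. Longest linear sequence: 12 steps (steps 2 to 13, from 3 to 17).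

**Steps most likely to fail**

Step 11 (the proposed new method). The carbenoid may attack the ether oxygen instead of the C–H bond, so that an oxonium ylide forms and a methyl shift gives a five-membered ring. Nitrogen loss may be slow at the doubly ortho-flanked diazo carbon, so that Wolff-type aryl migration or bimolecular reactions take over. The facial selectivity may also be poor. Fallback, known chemistry only, setting out from 13 and coming back at 15: one methyl ether next to the ketone is cleaved by chelation control (MgI2·OEt2, toluene/Et2O, 50 °C) to give the 2-hydroxy-6-methoxy deoxybenzoin F1. Condensation with N,N-dimethylformamide dimethyl acetal (toluene, 90 °C) supplies C2 and closes ring C as the isoflavone F2. Asymmetric transfer hydrogenation (RuCl[(R,R)-TsDPEN](p-cymene), HCO2H/Et3N, EtOAc) first reduces the C2=C3 bond to the racemic, rapidly epimerising isoflavanone F3 (not isolated). By dynamic kinetic resolution it then reduces the ketone to the cis-(3R,4R)-isoflavan-4-ol F4; the (R,R)-diamine is chosen by analogy with aryl alkyl ketone reductions. Buffered Dess–Martin oxidation (NaHCO3, CH2Cl2, 0 °C) restores the C4 ketone without touching C3 and gives 15.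

Step 12. Enolisation of the magnesium-chelated ketone may erode the C3 configuration, and acid formed on work-up may add to the prenyl alkene. Fallback, setting out from 13 and coming back at 17, which moves the ether cleavage ahead of the stereocentre: 13 is mono-demethylated as above to the 2-hydroxy-6-methoxy deoxybenzoin F1. The phenol is silylated (TIPSCl, imidazole, DMAP, DMF, 40 °C) to the 2-methoxy-4,6-bis(triisopropylsilyloxy) deoxybenzoin F5. Diazo transfer (p-ABSA, DBU, MeCN) gives the diazo ketone F6. The insertion of step 11 (Rh2(S-PTTL)4, PhCF3), by then established, closes ring C onto the one remaining methoxy group to give the (3R)-5,7-bis-O-TIPS isoflavanone F7. A single treatment with HF·pyridine (pyridine, THF) then frees all four phenols and gives 17. This variant gives up the second methoxy group as an insertion site and relies on the hindered ortho silyl ether not migrating.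

Step 9. The aryllithium may act as a base and deprotonate the benzylic α-position of the amide, returning both partners, or attack may be slow for steric reasons. Fallback, setting out from 11 (with 12) and coming back at 13, by carbonyl addition and oxidation with a far less basic nucleophile: 11 is reduced (i-Bu2AlH, THF, −78 °C) to the arylacetaldehyde F8. Aryllithium 12 is transmetallated with anhydrous CeCl3 (THF, −78 °C) to the dichloro(aryl)cerium reagent F9. Addition of F9 to F8 gives, after work-up, the secondary alcohol F10. Because this electron-rich benzylic alcohol ionises easily, it is oxidised at once (Dess–Martin periodinane, NaHCO3, CH2Cl2) to 13.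

**Further compounds**

F1 | step 11 | 1-[2-hydroxy-6-methoxy-4-(triisopropylsilyloxy)phenyl]-2-[2,2-di-tert-butyl-7-methoxy-6-(3-methylbut-2-en-1-yl)-1,3,2-benzodioxasilol-4-yl]ethan-1-one | COc1cc(O[Si](C(C)C)(C(C)C)C(C)C)cc(O)c1C(=O)Cc1cc(CC=C(C)C)c(OC)c2O[Si](C(C)(C)C)(C(C)(C)C)Oc12
F2 | step 11 | 3-[2,2-di-tert-butyl-7-methoxy-6-(3-methylbut-2-en-1-yl)-1,3,2-benzodioxasilol-4-yl]-5-methoxy-7-(triisopropylsilyloxy)-4H-chromen-4-one | COc1cc(O[Si](C(C)C)(C(C)C)C(C)C)cc2occ(-c3cc(CC=C(C)C)c(OC)c4O[Si](C(C)(C)C)(C(C)(C)C)Oc34)c(=O)c12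
F3 | step 11 | racemic 3-[2,2-di-tert-butyl-7-methoxy-6-(3-methylbut-2-en-1-yl)-1,3,2-benzodioxasilol-4-yl]-5-methoxy-7-(triisopropylsilyloxy)-2,3-dihydro-4H-chromen-4-one | COc1c(CC=C(C)C)cc(C2COc3cc(O[Si](C(C)C)(C(C)C)C(C)C)cc(OC)c3C2=O)c2O[Si](C(C)(C)C)(C(C)(C)C)Oc12
F4 | step 11 | (3R,4R)-3-[2,2-di-tert-butyl-7-methoxy-6-(3-methylbut-2-en-1-yl)-1,3,2-benzodioxasilol-4-yl]-5-methoxy-7-(triisopropylsilyloxy)-3,4-dihydro-2H-chromen-4-ol | COc1cc(O[Si](C(C)C)(C(C)C)C(C)C)cc2OC[C@@H](c3cc(CC=C(C)C)c(OC)c4O[Si](C(C)(C)C)(C(C)(C)C)Oc34)[C@@H](O)c12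
F5 | step 12 | 1-[2-methoxy-4,6-bis(triisopropylsilyloxy)phenyl]-2-[2,2-di-tert-butyl-7-methoxy-6-(3-methylbut-2-en-1-yl)-1,3,2-benzodioxasilol-4-yl]ethan-1-one | COc1cc(O[Si](C(C)C)(C(C)C)C(C)C)cc(O[Si](C(C)C)(C(C)C)C(C)C)c1C(=O)Cc1cc(CC=C(C)C)c(OC)c2O[Si](C(C)(C)C)(C(C)(C)C)Oc12
F6 | step 12 | 2-diazo-1-[2-methoxy-4,6-bis(triisopropylsilyloxy)phenyl]-2-[2,2-di-tert-butyl-7-methoxy-6-(3-methylbut-2-en-1-yl)-1,3,2-benzodioxasilol-4-yl]ethan-1-one | COc1cc(O[Si](C(C)C)(C(C)C)C(C)C)cc(O[Si](C(C)C)(C(C)C)C(C)C)c1C(=O)C(=[N+]=[N-])c1cc(CC=C(C)C)c(OC)c2O[Si](C(C)(C)C)(C(C)(C)C)Oc12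
F7 | step 12 | (3R)-3-[2,2-di-tert-butyl-7-methoxy-6-(3-methylbut-2-en-1-yl)-1,3,2-benzodioxasilol-4-yl]-5,7-bis(triisopropylsilyloxy)-2,3-dihydro-4H-chromen-4-one | COc1c(CC=C(C)C)cc([C@@H]2COc3cc(O[Si](C(C)C)(C(C)C)C(C)C)cc(O[Si](C(C)C)(C(C)C)C(C)C)c3C2=O)c2O[Si](C(C)(C)C)(C(C)(C)C)Oc12
F8 | step 9 | [2,2-di-tert-butyl-7-methoxy-6-(3-methylbut-2-en-1-yl)-1,3,2-benzodioxasilol-4-yl]acetaldehyde | O=CCc1cc(CC=C(C)C)c(OC)c2O[Si](C(C)(C)C)(C(C)(C)C)Oc12
F9 | step 9 | dichloro[2,6-dimethoxy-4-(triisopropylsilyloxy)phenyl]cerium | COc1cc(O[Si](C(C)C)(C(C)C)C(C)C)cc(OC)c1[Ce](Cl)Cl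
F10 | step 9 | racemic 1-[2,6-dimethoxy-4-(triisopropylsilyloxy)phenyl]-2-[2,2-di-tert-butyl-7-methoxy-6-(3-methylbut-2-en-1-yl)-1,3,2-benzodioxasilol-4-yl]ethan-1-ol | COc1cc(O[Si](C(C)C)(C(C)C)C(C)C)cc(OC)c1C(O)Cc1cc(CC=C(C)C)c(OC)c2O[Si](C(C)(C)C)(C(C)(C)C)Oc12
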